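**Plan**

- Retrosynthesis: remove the two MOM ethers, return the diaryl ketone to a silyl-protected carbinol, open the pyran at O1–C2 and C3–C4 (isobutenyl Grignard on a salicylaldehyde, then oxa-6π closure), and cut ring B at C4a–C5 and C7–C8 (Michael–Claisen). Then cut the enoate C=C (cross-metathesis) and the aryl–carbinol bond (vinyl addition).
- Enabling feature: ring B carries its oxygens on C7 and C8a in a 1,3-relationship. C5 is meta to both, so it can be the β-carbon of an enoate. C4a is ortho/para to them, so it can be the carboxyl-bearing carbon of a resorcylate.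
- Forward order: ring A is bought and extended to a γ-aryl-γ-silyloxy enoate. Ring B is then built as a cyclohexane-1,3-dione and dehydrogenated to the resorcylate. The pyran ring closes last, followed by carbinol oxidation and MOM removal.
- Stereochemistry: the target is achiral. The carbinol centre and the ring sp3 centres are carried as mixtures and erased by aromatisation and oxidation. Only the E-enoate geometry matters, and it comes from thermodynamic cross-metathesis.

Key step: step 5

Remark: ring A carries its future hydroxyl as a MOM ether from the start, so no late O-demethylation is needed; 2-hydroxy-4,6-dimethoxybenzaldehyde is assumed to be commercially available. Abbreviations: Ar = 2,4-dimethoxy-6-(methoxymethoxy)phenyl, TBS = tert-butyldimethylsilyl, MOM = methoxymethyl.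

**Route**

Step 1
Reactants: 1 2-hydroxy-4,6-dimethoxybenzaldehyde
Product: 2 2,4-dimethoxy-6-(methoxymethoxy)benzaldehyde
Conditions: NaH, DMF, 0 °C; MOMCl, 0 °C → rt
Reagents that add atoms: chloromethyl methyl ether (MOMCl), COCCl
Why: Williamson-type O-alkylation of the sodium phenoxide gives an acetal that should survive the Grignard, alkoxide, hydride and fluoride steps and fall off in the final acidic step.

Step 2
Reactants: 2 2,4-dimethoxy-6-(methoxymethoxy)benzaldehyde
Product: 3 rac-1-(Ar)prop-2-en-1-ol
Conditions: H2C=CHMgBr, THF, −78 → 0 °C; aq. NaH2PO4/Na2HPO4 buffer (pH 7)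
Reagents that add atoms: vinylmagnesium bromide, C=C[Mg]Br
Why: Grignard 1,2-addition to the aryl aldehyde gives the racemic allylic carbinol, whose centre later becomes the ketone carbon and needs no control; the neutral work-up avoids ionisation of the electron-rich benzylic alcohol.

Step 3
Reactants: 3 rac-1-(Ar)prop-2-en-1-ol
Product: 4 rac-tert-butyl{[1-(Ar)prop-2-en-1-yl]oxy}dimethylsilane
Conditions: TBSCl, imidazole, cat. DMAP, DMF, rt → 40 °C
Reagents that add atoms: tert-butyldimethylsilyl chloride, CC(C)(C)[Si](C)(C)Cl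
Why: imidazole-mediated silylation caps the carbinol under non-acidic conditions, which suppresses its ionisation and prevents lactonisation onto the ester once ring B has been built.

Step 4
Reactants: 4 rac-tert-butyl{[1-(Ar)prop-2-en-1-yl]oxy}dimethylsilane; 5 methyl acrylate
Product: 6 methyl (2E)-4-[(TBS)oxy]-4-(Ar)but-2-enoate (racemic)
Conditions: methyl acrylate (5 equiv), second-generation Hoveyda–Grubbs catalyst RuCl2(H2IMes)(=CH-C6H4-2-O-i-Pr) (5 mol %), CH2Cl2, 40 °C
Reagents that add atoms: methyl acrylate, C=CC(=O)OC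
Why: olefin cross-metathesis between a terminal allylic silyl ether and an excess of acrylate should give the conjugated ester as the thermodynamically favoured E isomer, with loss of ethene.

Step 5
Reactants: 6 methyl (2E)-4-[(TBS)oxy]-4-(Ar)but-2-enoate; 7 methyl acetoacetate
Product: 9 methyl 6-{[(TBS)oxy](Ar)methyl}-2,4-dioxocyclohexane-1-carboxylate (diastereomer and enol mixture), via acyclic Michael adduct 8 (not isolated)
Conditions: NaOMe (1.2 equiv), methyl acetoacetate (1.2 equiv), MeOH, rt then 65 °C; cold 1 M HCl to pH 4–5, EtOAc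
Reagents that add atoms: methyl acetoacetate, CC(=O)CC(=O)OC
Why: Methoxide generates the doubly stabilised acetoacetate enolate, which adds in Michael fashion to the enoate β-carbon of 6 (new C1–C6 bond of the carbocycle, the future C4a–C5 bond) to give 8; proton exchange then lets the methyl-ketone enolate attack the chain ester in a Claisen (Dieckmann-type) condensation that expels methoxide and forms the C3–C4 bond (future C8–C7). The closest known reaction is the acetoacetate–crotonate condensation that gives dihydroorsellinates. The single ring closes in the 6-exo-trig mode and should be pulled to completion because the product is deprotonated to the vinylogous carboxylate of the 1,3-dione. Two ring stereocentres (C1, C6) arise next to the existing carbinol centre without control, which is immaterial because all of them become sp2 in steps 6 and 12. The selectivity required is regiochemical: the donor must bond to the carbon that carries the aryl carbinol, and this is secured because the ester is the only acceptor carbonyl in 6, the benzylic oxygen being held as a silyl ether and not as a ketone. No other ring size competes, since the alternative enolate–carbonyl pairings would give four-membered rings.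

Step 6
Reactants: 9 methyl 6-{[(TBS)oxy](Ar)methyl}-2,4-dioxocyclohexane-1-carboxylate
Product: 12 methyl 2-{[(TBS)oxy](Ar)methyl}-4,6-dihydroxybenzoate (racemic), via C1 phenylselenide 10 (not isolated), via C1 selenoxide 11 (not isolated)
Conditions: LiN(i-Pr)2 (2.3 equiv), THF, −78 → −30 °C; PhSeBr (1.1 equiv), −78 °C; H2O quench; then 30 % H2O2, pyridine, CH2Cl2, 0 °C → rt
Reagents that add atoms: none
Why: the dianion (dione enolate plus ester enolate at C1) should be selenenylated at the last-formed C1 carbanion, and oxidation followed by syn-selenoxide elimination toward C6–H gives a cyclohexenedione that tautomerises to the resorcylate; the sequence stays basic or buffered, which spares the ionisation-prone benzylic silyl ether that acidic halogen-based aromatisations would endanger.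

Step 7
Reactants: 12 methyl 2-{[(TBS)oxy](Ar)methyl}-4,6-dihydroxybenzoate
Product: 13 methyl 2-{[(TBS)oxy](Ar)methyl}-6-hydroxy-4-(methoxymethoxy)benzoate
Conditions: MOMCl (1.1 equiv), K2CO3, acetone, 0 °C → rt
Reagents that add atoms: chloromethyl methyl ether (MOMCl), COCCl
Why: selective phenol O-alkylation should take place at the hydroxyl para to the ester, because the ortho hydroxyl is hydrogen-bonded to the ester carbonyl and is the less acidic and less nucleophilic of the two.

Step 8
Reactants: 13 methyl 2-{[(TBS)oxy](Ar)methyl}-6-hydroxy-4-(methoxymethoxy)benzoate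
Product: 14 3-{[(TBS)oxy](Ar)methyl}-2-(hydroxymethyl)-5-(methoxymethoxy)phenol
Conditions: i-Bu2AlH (4 equiv), CH2Cl2, −78 → 0 °C; aq. KNaC4H4O6 (potassium sodium tartrate)
Reagents that add atoms: none
Why: hydride reduction of the salicylate ester to the benzylic alcohol is assisted by the aluminium phenoxide formed first, and the low temperature with a non-acidic tartrate work-up should keep the silyl ether in place and the salicyl alcohol from dehydrating.

Step 9
Reactants: 14 3-{[(TBS)oxy](Ar)methyl}-2-(hydroxymethyl)-5-(methoxymethoxy)phenol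
Product: 15 2-{[(TBS)oxy](Ar)methyl}-6-hydroxy-4-(methoxymethoxy)benzaldehyde
Conditions: activated MnO2 (excess), CH2Cl2, rt
Reagents that add atoms: none
Why: heterogeneous MnO2 oxidation is selective for the benzylic primary alcohol and stops at the hydrogen-bonded salicylaldehyde under neutral conditions.

Step 10
Reactants: 15 2-{[(TBS)oxy](Ar)methyl}-6-hydroxy-4-(methoxymethoxy)benzaldehyde
Product: 18 tert-butyl{(Ar)[7-(methoxymethoxy)-2,2-dimethyl-2H-chromen-5-yl]methoxy}dimethylsilane (racemic), via allylic carbinol 16 (not isolated), via o-quinone methide 17 (not isolated)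
Conditions: Me2C=CHMgBr (3 equiv), THF, −20 → 0 °C; aq. NaH2PO4/Na2HPO4 buffer (pH 7); crude carbinol in PhMe, 4 Å MS, 90 °C
Reagents that add atoms: 2-methylprop-1-en-1-ylmagnesium bromide, CC(C)=C[Mg]Br
Why: Grignard 1,2-addition gives an o-hydroxybenzylic allylic alcohol that, activated by the ortho and para oxygens, should lose water thermally to the o-quinone methide, which closes by oxa-6π electrocyclisation to the 2,2-dimethyl-2H-chromene.

Step 11
Reactants: 18 tert-butyl{(Ar)[7-(methoxymethoxy)-2,2-dimethyl-2H-chromen-5-yl]methoxy}dimethylsilane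
Product: 19 (Ar)[7-(methoxymethoxy)-2,2-dimethyl-2H-chromen-5-yl]methanol (racemic)
Conditions: Bu4NF, THF, 0 → 40 °C; chromatography on Et3N-deactivated silica
Reagents that add atoms: none
Why: fluoride-mediated desilylation frees the diaryl carbinol under basic conditions, with the phenols still masked and no acid present to ionise the doubly benzylic alcohol.

Step 12
Reactants: 19 (Ar)[7-(methoxymethoxy)-2,2-dimethyl-2H-chromen-5-yl]methanol
Product: 20 (Ar)[7-(methoxymethoxy)-2,2-dimethyl-2H-chromen-5-yl]methanone
Conditions: Dess–Martin periodinane, NaHCO3, CH2Cl2, 0 °C → rt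
Reagents that add atoms: none
Why: Dess–Martin oxidation converts hindered secondary benzylic alcohols to ketones at room temperature, and the bicarbonate buffer removes the acetic acid that could ionise the carbinol or attack the chromene.

Step 13
Reactants: 20 (Ar)[7-(methoxymethoxy)-2,2-dimethyl-2H-chromen-5-yl]methanone
Product: 21 (2-hydroxy-4,6-dimethoxyphenyl)(7-hydroxy-2,2-dimethyl-2H-chromen-5-yl)methanone
Conditions: 2 M HCl in MeOH, 40 °C
Reagents that add atoms: none
Why: acid-catalysed acetal methanolysis removes both aryl MOM ethers, the one ortho to the carbonyl being assisted by chelation, under conditions that 2,2-dimethylchromenes and the methyl ethers should tolerate.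

**Compound list**

1 | 2-hydroxy-4,6-dimethoxybenzaldehyde | COc1cc(O)c(C=O)c(OC)c1 | starting material
2 | 2,4-dimethoxy-6-(methoxymethoxy)benzaldehyde | COCOc1cc(OC)cc(OC)c1C=O | intermediate
3 | rac-1-[2,4-dimethoxy-6-(methoxymethoxy)phenyl]prop-2-en-1-ol | C=CC(O)c1c(OC)cc(OC)cc1OCOC | intermediate
4 | rac-tert-butyl({1-[2,4-dimethoxy-6-(methoxymethoxy)phenyl]prop-2-en-1-yl}oxy)dimethylsilane | C=CC(O[Si](C)(C)C(C)(C)C)c1c(OC)cc(OC)cc1OCOC | intermediate
5 | methyl acrylate | C=CC(=O)OC | starting material
6 | methyl (2E)-4-[(tert-butyldimethylsilyl)oxy]-4-[2,4-dimethoxy-6-(methoxymethoxy)phenyl]but-2-enoate (racemic) | COC(=O)/C=C/C(O[Si](C)(C)C(C)(C)C)c1c(OC)cc(OC)cc1OCOC | intermediate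
7 | methyl acetoacetate (methyl 3-oxobutanoate) | CC(=O)CC(=O)OC | starting material
8 | dimethyl 2-acetyl-3-{[(tert-butyldimethylsilyl)oxy][2,4-dimethoxy-6-(methoxymethoxy)phenyl]methyl}pentanedioate (diastereomer mixture, not isolated) | COC(=O)CC(C(C(C)=O)C(=O)OC)C(O[Si](C)(C)C(C)(C)C)c1c(OC)cc(OC)cc1OCOC | intermediate
9 | methyl 6-{[(tert-butyldimethylsilyl)oxy][2,4-dimethoxy-6-(methoxymethoxy)phenyl]methyl}-2,4-dioxocyclohexane-1-carboxylate (diastereomer mixture) | COC(=O)C1C(=O)CC(=O)CC1C(O[Si](C)(C)C(C)(C)C)c1c(OC)cc(OC)cc1OCOC | intermediate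
10 | methyl 6-{[(tert-butyldimethylsilyl)oxy][2,4-dimethoxy-6-(methoxymethoxy)phenyl]methyl}-2,4-dioxo-1-(phenylselanyl)cyclohexane-1-carboxylate (not isolated) | COC(=O)C1([Se]c2ccccc2)C(=O)CC(=O)CC1C(O[Si](C)(C)C(C)(C)C)c1c(OC)cc(OC)cc1OCOC | intermediate
11 | methyl 6-{[(tert-butyldimethylsilyl)oxy][2,4-dimethoxy-6-(methoxymethoxy)phenyl]methyl}-2,4-dioxo-1-(phenylseleninyl)cyclohexane-1-carboxylate (not isolated) | COC(=O)C1([Se](=O)c2ccccc2)C(=O)CC(=O)CC1C(O[Si](C)(C)C(C)(C)C)c1c(OC)cc(OC)cc1OCOC | intermediate
12 | methyl 2-{[(tert-butyldimethylsilyl)oxy][2,4-dimethoxy-6-(methoxymethoxy)phenyl]methyl}-4,6-dihydroxybenzoate (racemic) | COC(=O)c1c(O)cc(O)cc1C(O[Si](C)(C)C(C)(C)C)c1c(OC)cc(OC)cc1OCOC | intermediate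
13 | methyl 2-{[(tert-butyldimethylsilyl)oxy][2,4-dimethoxy-6-(methoxymethoxy)phenyl]methyl}-6-hydroxy-4-(methoxymethoxy)benzoate (racemic) | COC(=O)c1c(O)cc(OCOC)cc1C(O[Si](C)(C)C(C)(C)C)c1c(OC)cc(OC)cc1OCOC | intermediate
14 | 3-{[(tert-butyldimethylsilyl)oxy][2,4-dimethoxy-6-(methoxymethoxy)phenyl]methyl}-2-(hydroxymethyl)-5-(methoxymethoxy)phenol (racemic) | OCc1c(O)cc(OCOC)cc1C(O[Si](C)(C)C(C)(C)C)c1c(OC)cc(OC)cc1OCOC | intermediate
15 | 2-{[(tert-butyldimethylsilyl)oxy][2,4-dimethoxy-6-(methoxymethoxy)phenyl]methyl}-6-hydroxy-4-(methoxymethoxy)benzaldehyde (racemic) | O=Cc1c(O)cc(OCOC)cc1C(O[Si](C)(C)C(C)(C)C)c1c(OC)cc(OC)cc1OCOC | intermediate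
16 | 3-{[(tert-butyldimethylsilyl)oxy][2,4-dimethoxy-6-(methoxymethoxy)phenyl]methyl}-2-(1-hydroxy-3-methylbut-2-en-1-yl)-5-(methoxymethoxy)phenol (diastereomer mixture, not isolated) | CC(C)=CC(O)c1c(O)cc(OCOC)cc1C(O[Si](C)(C)C(C)(C)C)c1c(OC)cc(OC)cc1OCOC | intermediate
17 | 5-{[(tert-butyldimethylsilyl)oxy][2,4-dimethoxy-6-(methoxymethoxy)phenyl]methyl}-3-(methoxymethoxy)-6-(3-methylbut-2-en-1-ylidene)cyclohexa-2,4-dien-1-one (o-quinone methide, side chain cis to the carbonyl, not isolated) | CC(C)=C/C=C1\C(=O)C=C(OCOC)C=C1C(O[Si](C)(C)C(C)(C)C)c1c(OC)cc(OC)cc1OCOC | intermediate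
18 | tert-butyl{[2,4-dimethoxy-6-(methoxymethoxy)phenyl][7-(methoxymethoxy)-2,2-dimethyl-2H-chromen-5-yl]methoxy}dimethylsilane (racemic) | CC1(C)C=Cc2c(O1)cc(OCOC)cc2C(O[Si](C)(C)C(C)(C)C)c1c(OC)cc(OC)cc1OCOC | intermediate
19 | [2,4-dimethoxy-6-(methoxymethoxy)phenyl][7-(methoxymethoxy)-2,2-dimethyl-2H-chromen-5-yl]methanol (racemic) | CC1(C)C=Cc2c(O1)cc(OCOC)cc2C(O)c1c(OC)cc(OC)cc1OCOC | intermediate
20 | [2,4-dimethoxy-6-(methoxymethoxy)phenyl][7-(methoxymethoxy)-2,2-dimethyl-2H-chromen-5-yl]methanone | CC1(C)C=Cc2c(O1)cc(OCOC)cc2C(=O)c1c(OC)cc(OC)cc1OCOC | intermediate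
21 | (2-hydroxy-4,6-dimethoxyphenyl)(7-hydroxy-2,2-dimethyl-2H-chromen-5-yl)methanone | COc1cc(O)c(C(=O)c2cc(O)cc3c2C=CC(C)(C)O3)c(OC)c1 | target

**Totals and risks**

Total step count: 13. Longest linear sequence: 13 steps (fully linear from 1).

Steps most likely to fail:

1. Step 5 (Michael–Claisen annulation). The conjugate addition may be slow at the β-carbon, which sits next to a crowded aryl silyloxy carbon. Methoxide may instead remove the γ-hydrogen of 6 and move the double bond out of conjugation, or the open-chain adduct may lose its acetyl group by retro-Claisen cleavage before it cyclises. The fallback changes the partners so that a better acceptor meets a better donor. It sets out from 4: cross-metathesis with but-3-en-2-one under the catalyst of step 4 should give (3E)-5-[(TBS)oxy]-5-(Ar)pent-3-en-2-one F1. Dimethyl malonate with NaOMe in MeOH (rt then 65 °C) should add to the enone to give the keto diester dimethyl 2-[1-[(TBS)oxy]-1-(Ar)-4-oxopentan-2-yl]propanedioate F2, which is not isolated; its methyl-ketone enolate closes onto one malonate ester. This is the classical malonate–enone route to dihydroresorcylates; the ring closes at C2–C3 instead of C3–C4, but the product is the same dione, so the fallback rejoins the route at 9.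

2. Step 6 (dehydrogenation to the resorcylate). Selenenylation may occur at C3 between the two ketones, where no syn-elimination is possible, or the peroxide stage may over-oxidise the electron-rich ring A. The fallback sets out from 9 and aromatises a preformed diene instead of an enolate. Me3SiCl and Et3N (MeCN, rt) should give the bis-silyl dienol ether methyl 6-{[(TBS)oxy](Ar)methyl}-2,4-bis[(trimethylsilyl)oxy]cyclohexa-1,3-diene-1-carboxylate F3. DDQ with 2,6-lutidine in CH2Cl2 at 0 °C should dehydrogenate this cyclohexa-1,3-diene to methyl 2-{[(TBS)oxy](Ar)methyl}-4,6-bis[(trimethylsilyl)oxy]benzoate F4. K2CO3 in MeOH at rt then removes the aryl trimethylsilyl groups, and the fallback rejoins the route at 12.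

3. Step 4 (cross-metathesis). Metathesis may stall at the hindered allylic position, and ruthenium hydride species may isomerise the allylic silyl ether to an enol ether. The fallback builds the enoate from an alkyne and sets out from 2. LiC≡CCO2Me (methyl propiolate, LiN(i-Pr)2, THF, −78 °C) should add to the aldehyde to give methyl 4-hydroxy-4-(Ar)but-2-ynoate F5. Hydroxyl-directed trans-hydroalumination with NaAlH2(OCH2CH2OMe)2 in THF at −72 °C, followed by protonation, should give methyl (2E)-4-hydroxy-4-(Ar)but-2-enoate F6. Silylation with TBSCl and imidazole in DMF then rejoins the route at 6.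

**Further compounds**

F1 | step 5 | (3E)-5-[(tert-butyldimethylsilyl)oxy]-5-[2,4-dimethoxy-6-(methoxymethoxy)phenyl]pent-3-en-2-one (racemic) | CC(=O)/C=C/C(O[Si](C)(C)C(C)(C)C)c1c(OC)cc(OC)cc1OCOC
F2 | step 5 | dimethyl 2-{1-[(tert-butyldimethylsilyl)oxy]-1-[2,4-dimethoxy-6-(methoxymethoxy)phenyl]-4-oxopentan-2-yl}propanedioate (diastereomer mixture) | COC(=O)C(C(=O)OC)C(CC(C)=O)C(O[Si](C)(C)C(C)(C)C)c1c(OC)cc(OC)cc1OCOC
F3 | step 6 | methyl 6-{[(tert-butyldimethylsilyl)oxy][2,4-dimethoxy-6-(methoxymethoxy)phenyl]methyl}-2,4-bis[(trimethylsilyl)oxy]cyclohexa-1,3-diene-1-carboxylate (diastereomer mixture) | COC(=O)C1=C(O[Si](C)(C)C)C=C(O[Si](C)(C)C)CC1C(O[Si](C)(C)C(C)(C)C)c1c(OC)cc(OC)cc1OCOC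
F4 | step 6 | methyl 2-{[(tert-butyldimethylsilyl)oxy][2,4-dimethoxy-6-(methoxymethoxy)phenyl]methyl}-4,6-bis[(trimethylsilyl)oxy]benzoate (racemic) | COC(=O)c1c(O[Si](C)(C)C)cc(O[Si](C)(C)C)cc1C(O[Si](C)(C)C(C)(C)C)c1c(OC)cc(OC)cc1OCOC
F5 | step 4 | methyl 4-hydroxy-4-[2,4-dimethoxy-6-(methoxymethoxy)phenyl]but-2-ynoate (racemic) | COC(=O)C#CC(O)c1c(OC)cc(OC)cc1OCOC
F6 | step 4 | methyl (2E)-4-hydroxy-4-[2,4-dimethoxy-6-(methoxymethoxy)phenyl]but-2-enoate (racemic) | COC(=O)/C=C/C(O)c1c(OC)cc(OC)cc1OCOC
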